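**Retrosynthetic overview**
1. Target 14 ⇐ flavanone 12 by removal of one silyl ether and one acetate (steps 9, 10); both geranyl groups, the ring A oxygens and C2 are already in place in 12.
2. Key disconnection: the C4–C4a bond of ring C. 12 ⇐ open-chain tertiary amide 10 by an intramolecular Vilsmeier–Haack-type acylation after Tf2O activation. Rings A and B are bought as arenes; ring C is the only ring formed, and it is formed last.
3. Enabling feature: on ring A, C4a is the only unsubstituted carbon ortho to O1 (C8 carries the geranyl group). It lies ortho to the oxygens on C8a and C5 and para to the oxygen on C7, and the O1–C2–C3 tether can deliver C4 only there (C6 is para to O1).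
4. 10 ⇐ phenol 5 + (R)-hydroxy amide 9 by Mitsunobu etherification with inversion (O1–C2 bond, C2 becomes S); 9 ⇐ β-keto ester 6 by asymmetric hydrogenation, aminolysis and phenol acetylation.
5. 5 ⇐ phloroglucinol 1 + two geraniol 2: C-geranylation, silylation of the hydroxyl para to the geranyl group, mono-O-geranylation.

Key step: step 8

Remark: β-keto ester 6 is taken as a catalogue compound; flavanone numbering is used (O1, C2, C3, C4, C4a, C5–C8, C8a; ring A benzo, ring B 2-aryl, ring C pyranone), and "geranyl" means (2E)-3,7-dimethylocta-2,6-dien-1-yl.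

**Step 1**
Reactants: 1 phloroglucinol; 2 geraniol
Product: 3 2-geranylphloroglucinol
Conditions: acidic Al2O3, ClCH2CH2Cl, reflux
Reagents that add atoms: none
Why: Al2O3-promoted ortho C-allylation of a phenol by an allylic alcohol (surface Friedel–Crafts allylation) should give one mono-geranyl triol, since the three ring CH positions of 1 are equivalent and bond formation at C1 of the geranyl unit keeps the E double bond.

**Step 2**
Reactants: 3 2-geranylphloroglucinol
Product: 4 2-geranyl-5-(triisopropylsilyloxy)benzene-1,3-diol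
Conditions: TIPSCl, imidazole, DMF, 0 °C
Reagents that add atoms: triisopropylsilyl chloride CC(C)[Si](Cl)(C(C)C)C(C)C
Why: Silylation with a bulky chlorosilane should take the one hydroxyl that has no ortho substituent (para to the geranyl group), the other two being shielded by the geranyl chain.

**Step 3**
Reactants: 4 2-geranyl-5-(triisopropylsilyloxy)benzene-1,3-diol; 2 geraniol
Product: 5 2-geranyl-3-(geranyloxy)-5-(triisopropylsilyloxy)phenol
Conditions: PPh3, DIAD, THF, 0 °C to rt (geraniol as limiting reagent)
Reagents that add atoms: none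
Why: Mitsunobu etherification with a primary allylic alcohol runs by SN2 at C1 of geraniol and keeps the E geometry; the two free hydroxyls of 4 are equivalent, so every mono-ether is 5, and unreacted 4 and the bis-ether are separated.

**Step 4**
Reactants: 6 ethyl 3-(4-hydroxyphenyl)-3-oxopropanoate
Product: 7 ethyl (3R)-3-hydroxy-3-(4-hydroxyphenyl)propanoate
Conditions: [RuCl(p-cymene)((S)-BINAP)]Cl (cat.), H2 (50 bar), EtOH, 40 °C
Reagents that add atoms: none
Why: Noyori-type asymmetric hydrogenation of a β-keto ester; hydride is delivered to the ester-chelated ketone on the face set by the (S)-diphosphine, which should give the (R)-carbinol (the sense that gives (S)-3-hydroxybutanoate from acetoacetate, the aryl group changing the descriptor).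

**Step 5**
Reactants: 7 ethyl (3R)-3-hydroxy-3-(4-hydroxyphenyl)propanoate
Product: 8 (3R)-3-hydroxy-3-(4-hydroxyphenyl)-N,N-dimethylpropanamide
Conditions: Me2NH (2 M in MeOH), 50 °C, sealed tube
Reagents that add atoms: dimethylamine CNC
Why: Aminolysis of a β-hydroxy ester by a small secondary amine (assisted by the β-hydroxyl) should give the tertiary amide without touching the carbinol centre.

**Step 6**
Reactants: 8 (3R)-3-hydroxy-3-(4-hydroxyphenyl)-N,N-dimethylpropanamide
Product: 9 4-[(1R)-3-(dimethylamino)-1-hydroxy-3-oxopropyl]phenyl acetate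
Conditions: Ac2O, aq. NaOH, THF, 0 °C
Reagents that add atoms: acetic anhydride CC(=O)OC(C)=O
Why: Schotten–Baumann acetylation acylates only the phenoxide, leaving the secondary alcohol free and turning the para oxygen into an acceptor that disfavours benzylic ionization in steps 7 and 8.

**Step 7**
Reactants: 5 2-geranyl-3-(geranyloxy)-5-(triisopropylsilyloxy)phenol; 9 4-[(1R)-3-(dimethylamino)-1-hydroxy-3-oxopropyl]phenyl acetate
Product: 10 (3S)-3-(4-acetoxyphenyl)-3-[2-geranyl-3-(geranyloxy)-5-(triisopropylsilyloxy)phenoxy]-N,N-dimethylpropanamide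
Conditions: PPh3, DIAD, toluene, 0 °C to rt
Reagents that add atoms: none
Why: Mitsunobu etherification of the phenol with the secondary benzylic alcohol proceeds by SN2 with inversion and so turns the (R)-carbinol into the (S)-aryl ether (the future C2); the amide is only weakly acidic at C3, which should limit elimination.

**Step 8**
Reactants: 10 (3S)-3-(4-acetoxyphenyl)-3-[2-geranyl-3-(geranyloxy)-5-(triisopropylsilyloxy)phenoxy]-N,N-dimethylpropanamide
Product: 12 (2S)-4'-acetoxy-8-geranyl-7-(geranyloxy)-5-(triisopropylsilyloxy)flavanone, via cyclic iminium triflate 11 (not isolated)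
Conditions: Tf2O, 2-fluoropyridine (excess), CH2Cl2, −78 to 0 °C; then H2O, THF, rt
Reagents that add atoms: water O
Why: Tf2O converts the tertiary amide into an O-triflyliminium ion (held as its 2-fluoropyridine adduct), whose carbon C4 is attacked by C4a of ring A; loss of triflate and of the C4a proton gives the conjugated cyclic iminium 11, which water hydrolyses to the C4 ketone. The closest known reaction type is the Vilsmeier–Haack acylation of electron-rich arenes with N,N-dimethylamides in its triflic anhydride/2-halopyridine form (electrophilic amide activation), used intramolecularly. Ring C closes in a 6-exo-trig mode (C4a onto the tethered iminium carbon, the C=N bond staying outside the new ring). No new stereocentre forms; C2 should be kept because no base able to open the β-aryloxy carbonyl unit (retro-oxa-Michael) is present and the 4-acetoxy group disfavours ionization of the benzylic C2–O1 bond. The step needs site selectivity on ring A and chemoselectivity against four trisubstituted alkenes and an allylic aryl ether: the O1–C2–C3 tether reaches only C4a (C8 is blocked, C6 lies para to O1), C4a is the most π-nucleophilic ring carbon, and the amide oxygen is the most nucleophilic site toward Tf2O at −78 °C while the weakly basic pyridine buffers the acid.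

**Step 9**
Reactants: 12 (2S)-4'-acetoxy-8-geranyl-7-(geranyloxy)-5-(triisopropylsilyloxy)flavanone
Product: 13 (2S)-4'-acetoxy-8-geranyl-7-(geranyloxy)-5-hydroxyflavanone
Conditions: TBAF, AcOH, THF, 0 °C
Reagents that add atoms: none
Why: Fluoride-mediated cleavage of the aryl silyl ether, buffered with acetic acid so that neither the acetate nor the base-sensitive flavanone (ring opening to the chalcone) should be affected.

**Step 10**
Reactants: 13 (2S)-4'-acetoxy-8-geranyl-7-(geranyloxy)-5-hydroxyflavanone
Product: 14 (2S)-8-geranyl-7-(geranyloxy)-5,4'-dihydroxyflavanone (CNP0103685.1)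
Conditions: NH4OAc, MeOH/H2O, rt
Reagents that add atoms: none
Why: Near-neutral ammonium acetate-mediated solvolysis of a phenyl acetate; without strong base C2 should not racemize through the chalcone, and the geranyl ether and alkenes are inert.

**Compound list**
1 | phloroglucinol (benzene-1,3,5-triol) | Oc1cc(O)cc(O)c1 | starting material
2 | geraniol | CC(C)=CCC/C(C)=C/CO | starting material
3 | 2-geranylphloroglucinol | CC(C)=CCC/C(C)=C/Cc1c(O)cc(O)cc1O | intermediate
4 | 2-geranyl-5-(triisopropylsilyloxy)benzene-1,3-diol | CC(C)=CCC/C(C)=C/Cc1c(O)cc(O[Si](C(C)C)(C(C)C)C(C)C)cc1O | intermediate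
5 | 2-geranyl-3-(geranyloxy)-5-(triisopropylsilyloxy)phenol | CC(C)=CCC/C(C)=C/COc1cc(O[Si](C(C)C)(C(C)C)C(C)C)cc(O)c1C/C=C(\C)CCC=C(C)C | intermediate
6 | ethyl 3-(4-hydroxyphenyl)-3-oxopropanoate | CCOC(=O)CC(=O)c1ccc(O)cc1 | starting material
7 | ethyl (3R)-3-hydroxy-3-(4-hydroxyphenyl)propanoate | CCOC(=O)C[C@@H](O)c1ccc(O)cc1 | intermediate
8 | (3R)-3-hydroxy-3-(4-hydroxyphenyl)-N,N-dimethylpropanamide | CN(C)C(=O)C[C@@H](O)c1ccc(O)cc1 | intermediate
9 | 4-[(1R)-3-(dimethylamino)-1-hydroxy-3-oxopropyl]phenyl acetate | CN(C)C(=O)C[C@@H](O)c1ccc(OC(C)=O)cc1 | intermediate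
10 | (3S)-3-(4-acetoxyphenyl)-3-[2-geranyl-3-(geranyloxy)-5-(triisopropylsilyloxy)phenoxy]-N,N-dimethylpropanamide | CN(C)C(=O)C[C@H](Oc1cc(O[Si](C(C)C)(C(C)C)C(C)C)cc(OC/C=C(\C)CCC=C(C)C)c1C/C=C(\C)CCC=C(C)C)c1ccc(OC(C)=O)cc1 | intermediate
11 | [(2S)-2-(4-acetoxyphenyl)-8-geranyl-7-(geranyloxy)-5-(triisopropylsilyloxy)chroman-4-ylidene]dimethylammonium triflate | CC(C)=CCC/C(C)=C/COc1cc(O[Si](C(C)C)(C(C)C)C(C)C)c2c(c1C/C=C(\C)CCC=C(C)C)O[C@H](c1ccc(OC(C)=O)cc1)CC2=[N+](C)C.[O-]S(=O)(=O)C(F)(F)F | intermediate (not isolated)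
12 | (2S)-4'-acetoxy-8-geranyl-7-(geranyloxy)-5-(triisopropylsilyloxy)flavanone | CC(C)=CCC/C(C)=C/COc1cc(O[Si](C(C)C)(C(C)C)C(C)C)c2c(c1C/C=C(\C)CCC=C(C)C)O[C@H](c1ccc(OC(C)=O)cc1)CC2=O | intermediate
13 | (2S)-4'-acetoxy-8-geranyl-7-(geranyloxy)-5-hydroxyflavanone | CC(C)=CCC/C(C)=C/COc1cc(O)c2c(c1C/C=C(\C)CCC=C(C)C)O[C@H](c1ccc(OC(C)=O)cc1)CC2=O | intermediate
14 | (2S)-8-geranyl-7-(geranyloxy)-5,4'-dihydroxyflavanone (CNP0103685.1) | CC(C)=CCC/C(C)=C/COc1cc(O)c2c(c1C/C=C(\C)CCC=C(C)C)O[C@H](c1ccc(O)cc1)CC2=O | target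

**Step count**
Total steps: 10. Longest linear sequence: 7 steps (1, 2, 3, 7, 8, 9, 10 from phloroglucinol; equally 4, 5, 6, 7, 8, 9, 10 from 6).

**Steps most likely to fail**

Step 7 (Mitsunobu etherification). The activated benzylic alcohol may lose a proton from C3 and collapse to the cinnamamide, or ionize and recombine with partial loss of configuration, because the ortho-substituted, weakly acidic phenol 5 attacks slowly. The fallback replaces alcohol activation by nucleophilic opening of a β-lactone; it sets out from 7 (with 5) and returns at 10. Ester 7 is saponified (LiOH, THF/H2O) to (3R)-3-hydroxy-3-(4-hydroxyphenyl)propanoic acid F1. The phenol is acetylated (Ac2O, aq. NaOH) to (3R)-3-(4-acetoxyphenyl)-3-hydroxypropanoic acid F2. Carboxyl activation (PhSO2Cl, pyridine, 0 °C) closes (4R)-4-(4-acetoxyphenyl)oxetan-2-one F3 with retention. The cesium phenoxide of 5 (Cs2CO3, MeCN) should open F3 by SN2 at the benzylic carbon with inversion to (3S)-3-(4-acetoxyphenyl)-3-[2-geranyl-3-(geranyloxy)-5-(triisopropylsilyloxy)phenoxy]propanoic acid F4. Amide coupling with Me2NH (EDC·HCl, HOBt) then gives 10.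

Step 8 (key ring closure). Three processes may interfere: loss of the aryloxide from the activated amide (retro-oxa-Michael through a keteniminium), ring opening and reclosure of the cyclic iminium with erosion of C2, and acid-induced cyclization of the geranyl chains. The fallback closes the same bond one oxidation level lower; it sets out from 10 and returns at 12. Cp2Zr(H)Cl (THF, rt) reduces the tertiary amide to (3S)-3-(4-acetoxyphenyl)-3-[2-geranyl-3-(geranyloxy)-5-(triisopropylsilyloxy)phenoxy]propanal F5. Me2AlCl (CH2Cl2, −78 °C) promotes intramolecular Friedel–Crafts hydroxyalkylation at C4a to (2S)-4'-acetoxy-8-geranyl-7-(geranyloxy)-5-(triisopropylsilyloxy)flavan-4-ol F6 (either C4 epimer serves). MnO2 (CH2Cl2, rt) oxidizes the benzylic alcohol to 12.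

Step 1 (C-geranylation). Over-allylation and acid-induced cyclization of the geranyl chain onto an ortho hydroxyl (chroman formation) may occur on the Al2O3 surface. The fallback uses directed ortho-metalation of protected phloroglucinol; it sets out from 1 and returns at 3. MOMCl and iPr2NEt (CH2Cl2) give 1,3,5-tris(methoxymethoxy)benzene F7. n-BuLi (THF, 0 °C), then CuBr·SMe2 and geranyl bromide, give 2-geranyl-1,3,5-tris(methoxymethoxy)benzene F8 by SN2 coupling of the aryl copper species. Catalytic HCl in MeOH at rt removes the three acetals to give 3.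

**Further compounds**
F1 | step 7 | (3R)-3-hydroxy-3-(4-hydroxyphenyl)propanoic acid | OC(=O)C[C@@H](O)c1ccc(O)cc1
F2 | step 7 | (3R)-3-(4-acetoxyphenyl)-3-hydroxypropanoic acid | OC(=O)C[C@@H](O)c1ccc(OC(C)=O)cc1
F3 | step 7 | (4R)-4-(4-acetoxyphenyl)oxetan-2-one | O=C1C[C@H](c2ccc(OC(C)=O)cc2)O1
F4 | step 7 | (3S)-3-(4-acetoxyphenyl)-3-[2-geranyl-3-(geranyloxy)-5-(triisopropylsilyloxy)phenoxy]propanoic acid | OC(=O)C[C@H](Oc1cc(O[Si](C(C)C)(C(C)C)C(C)C)cc(OC/C=C(\C)CCC=C(C)C)c1C/C=C(\C)CCC=C(C)C)c1ccc(OC(C)=O)cc1
F5 | step 8 | (3S)-3-(4-acetoxyphenyl)-3-[2-geranyl-3-(geranyloxy)-5-(triisopropylsilyloxy)phenoxy]propanal | O=CC[C@H](Oc1cc(O[Si](C(C)C)(C(C)C)C(C)C)cc(OC/C=C(\C)CCC=C(C)C)c1C/C=C(\C)CCC=C(C)C)c1ccc(OC(C)=O)cc1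
F6 | step 8 | (2S)-4'-acetoxy-8-geranyl-7-(geranyloxy)-5-(triisopropylsilyloxy)flavan-4-ol | CC(C)=CCC/C(C)=C/COc1cc(O[Si](C(C)C)(C(C)C)C(C)C)c2c(c1C/C=C(\C)CCC=C(C)C)O[C@H](c1ccc(OC(C)=O)cc1)CC2O
F7 | step 1 | 1,3,5-tris(methoxymethoxy)benzene | COCOc1cc(OCOC)cc(OCOC)c1
F8 | step 1 | 2-geranyl-1,3,5-tris(methoxymethoxy)benzene | CC(C)=CCC/C(C)=C/Cc1c(OCOC)cc(OCOC)cc1OCOC
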